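Atoms are cited in elemane numbering: C10 is the quaternary ring carbon carrying the C14 methyl and the C1=C2 vinyl, C9 the ring methylene, C8 the acyloxy carbon, C7 and C6 the lactone ring-fusion carbons, C11(=C13)–C12 the enoate, and C5 carries C4(=C3)–C15. Compounds carry the numbers of the route.

## The problem

Compound 33 is an elemane-type lactone: one cyclohexane (C5–C10) carries five stereocentres, of which C5, C6, C7 and C8 are contiguous, while the quaternary C10 (methyl, vinyl) is separated from C8 by the C9 methylene. An α-methylene-γ-butyrolactone is trans-fused across C6–C7, C8 bears an (R)-3-hydroxy-2-methylpropanoate, and C5 a 3-hydroxyprop-1-en-2-yl group (C4=C3, C15–OH). In the chair the substituents on C5, C6, C7 and C8 are all equatorial and alternately trans, so these four centres can be relayed from one another through a single chair. At C10 the methyl is equatorial and the vinyl axial, cis to the C5 side chain; C10 has no directing neighbour and has to be set by absolute control before the ring exists. Three groups dictate the order of events: the exocyclic enoate C11=C13 (a Michael acceptor that tolerates neither enolate chemistry elsewhere nor basic nucleophiles), the side-chain ester with its epimerisable α-centre, and the two primary hydroxyls that must stay distinguishable from the C8 oxygen; the terminal alkenes add a sensitivity to strong acid. The feature that allows a short ring synthesis is the C6 carbinol with a trans 2-propenyl unit on C5, the isopulegol pattern. It is the retron of an intramolecular carbonyl-ene reaction between a C6 aldehyde and a C5=C4 prenyl-type alkene, which forms C5–C6, closes the cyclohexane and leaves the C4=C3 methylene in one operation.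

## Retrosynthesis

**C15–O.** Target 33 is the desilylation product of 32, and 32 is cut at C15–O to give 31, in which C15 is a plain methyl. In 31 the C4=C3 alkene is the only electron-rich alkene with allylic hydrogens: the vinyl group sits on quaternary C10 and C11=C13 is electron-poor. Against carrying a protected C15 oxygen from the start, this cut avoids telling two primary hydroxyls apart from the C8 oxygen and keeps the prenyl-type alkene of the key step unfunctionalised. The forward reaction must hydroxylate the methyl rather than the hindered C5 methine and stop at the alcohol.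

**Acyl–O8.** Ester 31 is cut into alcohol 26 and acid 29; 29 comes from the Roche ester 27 through silyl ether 28. The side chain is attached after all enolate chemistry on the lactone, because its α-centre would not survive a strong base. The esterification has to acylate a secondary, equatorial hydroxyl next to a Michael acceptor without epimerising the acid.

**C11=C13 and O8–Si.** Alcohol 26 comes from silyl ether 25, whose exocyclic methylene is cut at C11=C13 back to Mannich base 23 and lactone 21. Putting C13 on after the lactone exists is the standard, reliable order; the C8 silyl ether stays until the enolate step is over so that no C8 alkoxide can translactonise.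

**O6–C12.** Lactone 21 is opened to hydroxy ester 20. In 20 the C6 hydroxyl and the C7 acetate arm are trans-diequatorial, so closure needs no stereochemical work.

**C5–C6 (key).** Cyclohexanol 20 is cut between C5 and C6 to give acyclic aldehyde 18. Cutting here rather than at C6–C7 or C5–C10 removes the ring and two stereocentres at once and leaves a chain whose three remaining centres (C7, C8, C10) are each accessible by reagent control. The forward carbonyl-ene reaction has to close through the one chair that places the C7 and C8 substituents equatorial.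

**C7–C8.** Aldehyde 18 is reached from alcohol 17, silyl ether 16 and aldol adduct 15, which is cut at C7–C8 into succinate imide 13 and aldehyde 9. The syn relationship of the C7 arm and the C8 oxygen is what an auxiliary-controlled syn-aldol delivers, and the imide carbonyl is the latent C6 aldehyde. The C12 ester is tert-butyl: a methyl ester would be attacked by the C8 aldolate and close the unwanted C8–O–C12 lactone.

**Imide.** Imide 13 is cut at the N–acyl bond into mono-tert-butyl succinate 10 and oxazolidinone 11.

**C5–C10.** Aldehyde 9 is taken back through alcohol 8 to triene 7, which is cut at C5–C10 into allylic phosphate 5 and alkenylboronate 6. An SN2′ substitution creates the quaternary centre and the C1=C2 vinyl together; no other cut at C10 gives both. The forward step must be γ-selective and enantioselective on a trisubstituted alkene.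

**Phosphate.** Phosphate 5 comes from allylic alcohol 4, which is cut at C10–C14 and C1–C2 to silyl ether 2 and 3-butyn-1-ol 1. Carbometalation with formaldehyde trapping fixes the (E)-geometry on which the face selectivity of the substitution depends.

## Roads not taken

**Alternative 1:** The cut is C6–C7, with the lactone C–O bond and C11=C13 released in the same operation. In the forward step SmI2 would reduce the C6 aldehyde of open-chain enoate A1 to a ketyl, which adds to C7 of the 2-(acetoxymethyl)enoate. The samarium enolate then expels acetate and the C6 alkoxide lactonises, giving bis-silyl ether A2.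
- Merits: one step builds the ring, C6, C7, the lactone and the exocyclic methylene, and the C15 oxygen is present from the start. After the ring closure only protecting-group changes and the acylation remain, three or four operations fewer than in the chosen endgame, with no lactone enolate and no late C–H oxidation.
- Weak points: A1 must already hold C5 and C10 as neighbouring stereocentres in an open chain, and C5 is at once α to the aldehyde and allylic, so it can epimerise or move into conjugation. The γ-silyloxy enoate can lose the C8 oxygen reductively and the allylic acetate can be reduced before the ketyl adds. The C6/C7 outcome rests on a folded transition state with four substituents on the chain.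
- Comparison: in step count after ring closure this road is better. The chosen plan sets against it that C5 is created only in the ring-forming event, that C7, the only centre next to the aldehyde of 18, is not allylic, and that every centre comes from a reagent-controlled reaction or from one chair.

**Alternative 2:** The cut is at C1=C2 and C4=C3, both seen as the ends of an opened cyclobutene. The second-generation Grubbs catalyst under ethylene would open the C1=C4 bond of bicyclic ketone A3 to give ketone A4.
- Merits: the cis relation of the C10 vinyl and the C5 side chain, the hardest relation in the target, is guaranteed by the cis-fused four-membered ring. Both terminal alkenes stay masked until late, and the opening is strain-driven.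
- Weak points: the key step forms no ring bond and no stereocentre; the whole burden moves to A3, a bicyclo[4.2.0]octenone with four stereocentres, probably from an enone–alkyne photocycloaddition with open regio- and facial selectivity. The trisubstituted cyclobutene carbon slows metathesis. In A4, C5 is α to the ketone and allylic. The C6 ketone must then be reduced by hydride delivered syn to the axial C10 vinyl to give the equatorial alcohol, which is the hindered trajectory. Lactonisation and methylenation are still needed.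
- Comparison: this road is stronger on the C5/C10 relation, which is fixed by the substrate and not by a transition state. The chosen plan sets against it that C6 is formed with its oxygen and configuration in the ring-closing step, with no ketone reduction and no epimerisable C5 next to a carbonyl.

**Alternative 3:** The cut is C5–C10 by a [3,3] shift. LiN(i-Pr)2 and Me3SiCl would turn ten-membered allylic lactone A5 into its silyl ketene acetal, which contracts (Ireland–Claisen) to cyclohexanecarboxylic acid A6 with the C4=C3 methylene in place.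
- Merits: C10 and C5 are set together through a cyclic transition state without an enantioselective catalyst, and the C15 oxygen is carried through.
- Weak points: A5 is a medium-ring lactone that already contains the γ-lactone, so its closure is the hardest ring size. The base must enolise the hindered macrolactone α-carbon (C10) in the presence of the more accessible γ-lactone CH2 (C11). Ketene acetal geometry and the boat/chair preference in the medium ring decide the C5/C10 relation. The C1 carboxyl of A6 needs three more steps at a neopentyl centre to become the vinyl group.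
- Comparison: this road is better in that C10 needs no asymmetric catalysis and C15 needs no late oxidation. The chosen plan sets against it an open-chain precursor with no macrocyclisation, no competing enolisation and a vinyl group present from the start.

Key step: step 12

Assumption: the enantiomer of the chiral ligand in step 4 is the one that delivers the alkenyl group to the face of 5 giving R at C10; both antipodes of such ligands are accessible, and the assignment would be checked on alcohol 8.

## Route

Step 1
Reactants: 1 3-butyn-1-ol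
Product: 2 tert-butyl(but-3-yn-1-yloxy)dimethylsilane
Conditions: TBSCl, imidazole, CH2Cl2, 0 °C → rt
Reagents that add atoms: tert-butyldimethylsilyl chloride, CC(C)(C)[Si](C)(C)Cl
Why: Standard silylation of a primary alcohol; the silyl ether masks the future C8 oxygen through the organometallic steps.

Step 2
Reactants: 2 tert-butyl(but-3-yn-1-yloxy)dimethylsilane
Product: 4 (E)-5-[(tert-butyldimethylsilyl)oxy]-3-methylpent-2-en-1-ol, via (E)-alkenyldimethylalane 3 (not isolated)
Conditions: Me3Al, Cp2ZrCl2 (cat.), CH2Cl2, 0 °C → rt; then (CH2O)n, THF, 0 °C → rt; aq. potassium sodium tartrate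
Reagents that add atoms: trimethylaluminium, C[Al](C)C; paraformaldehyde (as formaldehyde), C=O
Why: Zirconium-catalysed syn-carboalumination puts methyl on the internal and aluminium on the terminal alkyne carbon, and the alkenylalane is hydroxymethylated with retention. This fixes the (E)-trisubstituted alkene whose geometry is translated into the C10 configuration in step 4.

Step 3
Reactants: 4 (E)-5-[(tert-butyldimethylsilyl)oxy]-3-methylpent-2-en-1-ol
Product: 5 diethyl (E)-5-[(tert-butyldimethylsilyl)oxy]-3-methylpent-2-en-1-yl phosphate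
Conditions: ClP(O)(OEt)2, Et3N, DMAP (cat.), CH2Cl2, 0 °C
Reagents that add atoms: diethyl chlorophosphate, CCOP(=O)(Cl)OCC
Why: O-Phosphorylation of a primary allylic alcohol; the phosphate is the leaving group needed for copper-catalysed SN2′ substitution.

Step 4
Reactants: 5 diethyl (E)-5-[(tert-butyldimethylsilyl)oxy]-3-methylpent-2-en-1-yl phosphate; 6 4,4,5,5-tetramethyl-2-(2-methylprop-1-en-1-yl)-1,3,2-dioxaborolane
Product: 7 tert-butyl{[(3R)-3-ethenyl-3,5-dimethylhex-4-en-1-yl]oxy}dimethylsilane
Conditions: CuCl (5 mol %), enantiopure sulfonate-bearing imidazolinium salt (carbene precursor, 5.5 mol %), NaOMe (1.5 equiv), THF, 22 → 60 °C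
Reagents that add atoms: none
Why: Copper-catalysed enantioselective allylic substitution with an alkenylboronate: methoxide transfers the 2-methylpropenyl group from boron to copper, and γ-attack on the (E)-phosphate forms C5–C10 and the C1=C2 vinyl. The ligand selects the alkene face and so sets R at C10; the reaction class is established for quaternary centres from trisubstituted allylic phosphates.

Step 5
Reactants: 7 tert-butyl{[(3R)-3-ethenyl-3,5-dimethylhex-4-en-1-yl]oxy}dimethylsilane
Product: 8 (3R)-3-ethenyl-3,5-dimethylhex-4-en-1-ol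
Conditions: n-Bu4NF, THF, 0 °C → rt
Reagents that add atoms: none
Why: Fluoride cleavage of a primary silyl ether; the alkenes are inert and the product is concentrated with care because it is volatile.

Step 6
Reactants: 8 (3R)-3-ethenyl-3,5-dimethylhex-4-en-1-ol
Product: 9 (3R)-3-ethenyl-3,5-dimethylhex-4-enal
Conditions: Dess–Martin periodinane, NaHCO3, CH2Cl2, 0 °C → rt
Reagents that add atoms: none
Why: Dess–Martin oxidation; the β-carbon is quaternary, so the aldehyde can neither conjugate nor lose configuration, and it is used directly.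

Step 7
Reactants: 10 4-tert-butoxy-4-oxobutanoic acid (mono-tert-butyl succinate); 11 (4R)-4-benzyl-1,3-oxazolidin-2-one
Product: 13 tert-butyl 4-[(4R)-4-benzyl-2-oxo-1,3-oxazolidin-3-yl]-4-oxobutanoate, via mixed pivalic anhydride 12 (not isolated)
Conditions: t-BuCOCl, Et3N, THF, −20 °C; then 11, LiCl, −20 °C → rt
Reagents that add atoms: none
Why: N-Acylation of the oxazolidinone through the mixed anhydride, which is attacked at the unhindered succinyl carbonyl. The tert-butyl ester is chosen so that the later C8 aldolate cannot lactonise onto C12.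

Step 8
Reactants: 13 tert-butyl 4-[(4R)-4-benzyl-2-oxo-1,3-oxazolidin-3-yl]-4-oxobutanoate; 9 (3R)-3-ethenyl-3,5-dimethylhex-4-enal
Product: 15 tert-butyl (3R,4S,6R)-3-{[(4R)-4-benzyl-2-oxo-1,3-oxazolidin-3-yl]carbonyl}-6-ethenyl-4-hydroxy-6,8-dimethylnon-7-enoate, via (Z)-boron enolate 14 (not isolated)
Conditions: n-Bu2BOTf, i-Pr2NEt, CH2Cl2, −78 → 0 °C; 9, −78 → 0 °C; then H2O2, MeOH, pH 7 buffer, 0 °C
Reagents that add atoms: none
Why: Evans syn-aldol: soft enolisation occurs only next to the imide, and the (Z)-boron enolate reacts through a Zimmerman–Traxler chair on the face away from the benzyl group. This sets C7 (R) and C8 (S) under auxiliary control, independent of the remote C10 centre.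

Step 9
Reactants: 15 tert-butyl (3R,4S,6R)-3-{[(4R)-4-benzyl-2-oxo-1,3-oxazolidin-3-yl]carbonyl}-6-ethenyl-4-hydroxy-6,8-dimethylnon-7-enoate
Product: 16 tert-butyl (3R,4S,6R)-3-{[(4R)-4-benzyl-2-oxo-1,3-oxazolidin-3-yl]carbonyl}-4-[(tert-butyldimethylsilyl)oxy]-6-ethenyl-6,8-dimethylnon-7-enoate
Conditions: TBSOTf, 2,6-lutidine, CH2Cl2, −78 → 0 °C
Reagents that add atoms: tert-butyldimethylsilyl triflate, CC(C)(C)[Si](C)(C)OS(=O)(=O)C(F)(F)F
Why: Silylation of the hindered aldol hydroxyl with the silyl triflate at low temperature; it blocks retro-aldol and C8-to-C12 lactonisation and supplies the bulky equatorial group for the key step.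

Step 10
Reactants: 16 tert-butyl (3R,4S,6R)-3-{[(4R)-4-benzyl-2-oxo-1,3-oxazolidin-3-yl]carbonyl}-4-[(tert-butyldimethylsilyl)oxy]-6-ethenyl-6,8-dimethylnon-7-enoate
Product: 17 tert-butyl (3S,4S,6R)-4-[(tert-butyldimethylsilyl)oxy]-6-ethenyl-3-(hydroxymethyl)-6,8-dimethylnon-7-enoate
Conditions: LiBH4, MeOH (1 equiv), THF, 0 °C
Reagents that add atoms: none
Why: Reductive removal of the auxiliary: LiBH4 reduces the imide carbonyl in preference to the tert-butyl ester and gives the C6 primary alcohol; the descriptor at C7 changes only because the priorities change.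

Step 11
Reactants: 17 tert-butyl (3S,4S,6R)-4-[(tert-butyldimethylsilyl)oxy]-6-ethenyl-3-(hydroxymethyl)-6,8-dimethylnon-7-enoate
Product: 18 tert-butyl (3R,4S,6R)-4-[(tert-butyldimethylsilyl)oxy]-6-ethenyl-3-formyl-6,8-dimethylnon-7-enoate
Conditions: Dess–Martin periodinane, NaHCO3, CH2Cl2, 0 °C → rt
Reagents that add atoms: none
Why: Buffered Dess–Martin oxidation gives the α-branched β-silyloxy aldehyde without C7 epimerisation or β-elimination; the aldehyde is taken on at once.

Step 12
Reactants: 18 tert-butyl (3R,4S,6R)-4-[(tert-butyldimethylsilyl)oxy]-6-ethenyl-3-formyl-6,8-dimethylnon-7-enoate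
Product: 20 tert-butyl 2-[(1S,2R,3S,4R,6S)-6-[(tert-butyldimethylsilyl)oxy]-4-ethenyl-2-hydroxy-4-methyl-3-(prop-1-en-2-yl)cyclohexyl]acetate, via chloro(methyl)aluminium alkoxide 19 (not isolated)
Conditions: Me2AlCl (1.2 equiv), CH2Cl2, −78 → −20 °C; aq. potassium sodium tartrate
Reagents that add atoms: none
Why: Me2AlCl binds the C6 aldehyde oxygen, and in a concerted but asynchronous ene process C5 of the C5=C4 alkene attacks C6 while a hydrogen of a C4 methyl moves to oxygen; this gives C5–C6, the C4=C3 methylene and, after loss of methane from aluminium, alkoxide 19, which the work-up hydrolyses to 20. The closest known reaction is the Lewis-acid-promoted carbonyl-ene cyclisation of citronellal to isopulegol. The cyclohexane closes in a 6-exo-trig sense at C5, with C4 and the carbonyl oxygen both ending outside the ring. The chain reacts through the chair in which the C8 silyl ether and the C7 acetate arm are equatorial, which places the C10 methyl equatorial and the C10 vinyl axial. At C6 the aluminium-bound oxygen takes the equatorial position, trans to the C7 arm, because the axial position is 1,3-diaxial to the C10 vinyl. At C5 the alkene is equatorial as well, since hydrogen transfer needs the C4 methyl next to the carbonyl oxygen; C4 therefore ends trans to O6 and cis to the C10 vinyl. The step needs trans C5/C6 selectivity in the correct chair and chemoselectivity for the aldehyde over the ester and for the prenyl-type alkene over the vinyl group; the first is secured by the three existing stereocentres, the second by the reactivity of the complexed aldehyde and the lack of allylic hydrogens on the vinyl group, while Me2AlCl scavenges the proton that would otherwise attack the silyl ether or the new alkene.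

Step 13
Reactants: 20 tert-butyl 2-[(1S,2R,3S,4R,6S)-6-[(tert-butyldimethylsilyl)oxy]-4-ethenyl-2-hydroxy-4-methyl-3-(prop-1-en-2-yl)cyclohexyl]acetate
Product: 21 (3aS,4S,6R,7S,7aR)-4-[(tert-butyldimethylsilyl)oxy]-6-ethenyl-6-methyl-7-(prop-1-en-2-yl)hexahydro-1-benzofuran-2(3H)-one
Conditions: camphor-10-sulfonic acid (0.2 equiv), CH2Cl2, rt → 40 °C
Reagents that add atoms: none
Why: Acid-catalysed intramolecular transesterification: the C6 hydroxyl and the C7 acetate arm are trans-diequatorial, so the trans-fused γ-lactone closes with loss of tert-butanol. A catalytic sulfonic acid in an aprotic solvent should leave the silyl ether and the 1,1-disubstituted alkene untouched.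

Step 14
Reactants: 21 (3aS,4S,6R,7S,7aR)-4-[(tert-butyldimethylsilyl)oxy]-6-ethenyl-6-methyl-7-(prop-1-en-2-yl)hexahydro-1-benzofuran-2(3H)-one
Product: 23 (3aS,4S,6R,7S,7aR)-4-[(tert-butyldimethylsilyl)oxy]-3-[(dimethylamino)methyl]-6-ethenyl-6-methyl-7-(prop-1-en-2-yl)hexahydro-1-benzofuran-2(3H)-one (C11 epimers), via lithium enolate 22 (not isolated)
Conditions: LiN(i-Pr)2, THF, −78 °C; then (Me2N=CH2)I, −78 °C → rt
Reagents that add atoms: Eschenmoser's salt (N,N-dimethylmethyleneiminium iodide), C[N+](C)=C.[I-]
Why: Enolisation at C11, the only acidic position, and Mannich reaction with the preformed iminium salt; the C11 configuration is irrelevant because C11 becomes sp2 in step 15.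

Step 15
Reactants: 23 (3aS,4S,6R,7S,7aR)-4-[(tert-butyldimethylsilyl)oxy]-3-[(dimethylamino)methyl]-6-ethenyl-6-methyl-7-(prop-1-en-2-yl)hexahydro-1-benzofuran-2(3H)-one
Product: 25 (3aS,4S,6R,7S,7aR)-4-[(tert-butyldimethylsilyl)oxy]-6-ethenyl-6-methyl-3-methylidene-7-(prop-1-en-2-yl)hexahydro-1-benzofuran-2(3H)-one, via trimethylammonium iodide 24 (not isolated)
Conditions: MeI, MeOH, rt; then aq. NaHCO3, CH2Cl2, rt
Reagents that add atoms: none
Why: N-Methylation and Hofmann-type β-elimination of trimethylamine give the exocyclic enoate C11=C13; this is the standard α-methylenation of γ-butyrolactones.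

Step 16
Reactants: 25 (3aS,4S,6R,7S,7aR)-4-[(tert-butyldimethylsilyl)oxy]-6-ethenyl-6-methyl-3-methylidene-7-(prop-1-en-2-yl)hexahydro-1-benzofuran-2(3H)-one
Product: 26 (3aR,4S,6R,7S,7aR)-6-ethenyl-4-hydroxy-6-methyl-3-methylidene-7-(prop-1-en-2-yl)hexahydro-1-benzofuran-2(3H)-one
Conditions: HF·pyridine, pyridine, THF, 0 °C → rt
Reagents that add atoms: none
Why: Buffered HF·pyridine removes the secondary silyl ether without a basic fluoride that could add to the enoate or trigger translactonisation to C8.

Step 17
Reactants: 27 methyl (2R)-3-hydroxy-2-methylpropanoate (Roche ester)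
Product: 28 methyl (2R)-3-[(tert-butyldimethylsilyl)oxy]-2-methylpropanoate
Conditions: TBSCl, imidazole, CH2Cl2, 0 °C → rt
Reagents that add atoms: tert-butyldimethylsilyl chloride, CC(C)(C)[Si](C)(C)Cl
Why: Silylation of the primary hydroxyl; the stereocentre is not touched.

Step 18
Reactants: 28 methyl (2R)-3-[(tert-butyldimethylsilyl)oxy]-2-methylpropanoate
Product: 29 (2R)-3-[(tert-butyldimethylsilyl)oxy]-2-methylpropanoic acid
Conditions: LiOH, THF/MeOH/H2O, 0 °C → rt; then aq. HCl to pH 3
Reagents that add atoms: lithium hydroxide, [Li+].[OH-]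
Why: Saponification at low temperature; the carboxylate formed is not enolised, so the α-centre is kept, and the silyl ether survives.

Step 19
Reactants: 29 (2R)-3-[(tert-butyldimethylsilyl)oxy]-2-methylpropanoic acid; 26 (3aR,4S,6R,7S,7aR)-6-ethenyl-4-hydroxy-6-methyl-3-methylidene-7-(prop-1-en-2-yl)hexahydro-1-benzofuran-2(3H)-one
Product: 31 (3aR,4S,6R,7S,7aR)-6-ethenyl-6-methyl-3-methylidene-2-oxo-7-(prop-1-en-2-yl)octahydro-1-benzofuran-4-yl (2R)-3-[(tert-butyldimethylsilyl)oxy]-2-methylpropanoate, via mixed trichlorobenzoic anhydride 30 (not isolated)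
Conditions: 2,4,6-Cl3C6H2COCl, Et3N, toluene, rt; then 26, DMAP, toluene, rt
Reagents that add atoms: none
Why: Yamaguchi esterification: DMAP attacks the aliphatic carbonyl of the mixed anhydride and the acylpyridinium acylates the equatorial C8 hydroxyl. The conditions are non-nucleophilic toward the enoate, and the short activation limits α-epimerisation of the acid.

Step 20
Reactants: 31 (3aR,4S,6R,7S,7aR)-6-ethenyl-6-methyl-3-methylidene-2-oxo-7-(prop-1-en-2-yl)octahydro-1-benzofuran-4-yl (2R)-3-[(tert-butyldimethylsilyl)oxy]-2-methylpropanoate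
Product: 32 (3aR,4S,6R,7R,7aR)-6-ethenyl-7-(3-hydroxyprop-1-en-2-yl)-6-methyl-3-methylidene-2-oxooctahydro-1-benzofuran-4-yl (2R)-3-[(tert-butyldimethylsilyl)oxy]-2-methylpropanoate
Conditions: SeO2 (0.3 equiv), t-BuOOH (3 equiv), CH2Cl2, 0 °C → rt
Reagents that add atoms: tert-butyl hydroperoxide, CC(C)(C)OO; selenium dioxide (oxygen carrier), O=[Se]=O
Why: Riley allylic oxidation: ene reaction of SeO2 at terminal C3 of the only electron-rich alkene with allylic hydrogens, then a [2,3] shift that returns the double bond to C4=C3 and puts oxygen on C15. The methyl hydrogens are favoured over the hindered C5 methine, the vinyl group has no allylic hydrogen, and the enoate is electron-poor; the descriptor at C5 changes only by priority.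

Step 21
Reactants: 32 (3aR,4S,6R,7R,7aR)-6-ethenyl-7-(3-hydroxyprop-1-en-2-yl)-6-methyl-3-methylidene-2-oxooctahydro-1-benzofuran-4-yl (2R)-3-[(tert-butyldimethylsilyl)oxy]-2-methylpropanoate
Product: 33 (3aR,4S,6R,7R,7aR)-6-ethenyl-7-(3-hydroxyprop-1-en-2-yl)-6-methyl-3-methylidene-2-oxooctahydro-1-benzofuran-4-yl (2R)-3-hydroxy-2-methylpropanoate (CNP0133858.4)
Conditions: HF·pyridine, pyridine, THF, 0 °C
Reagents that add atoms: none
Why: Buffered HF·pyridine cleaves the primary silyl ether; no base is present that could epimerise the side-chain α-centre, move the acyl group or add to the enoate.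

## Compound list

1 | 3-butyn-1-ol | C#CCCO | starting material
2 | tert-butyl(but-3-yn-1-yloxy)dimethylsilane | C#CCCO[Si](C)(C)C(C)(C)C | intermediate
3 | (E)-{4-[(tert-butyldimethylsilyl)oxy]-2-methylbut-1-en-1-yl}dimethylalane | C[Al](C)/C=C(\C)CCO[Si](C)(C)C(C)(C)C | intermediate (not isolated)
4 | (E)-5-[(tert-butyldimethylsilyl)oxy]-3-methylpent-2-en-1-ol | OC/C=C(\C)CCO[Si](C)(C)C(C)(C)C | intermediate
5 | diethyl (E)-5-[(tert-butyldimethylsilyl)oxy]-3-methylpent-2-en-1-yl phosphate | CCOP(=O)(OCC)OC/C=C(\C)CCO[Si](C)(C)C(C)(C)C | intermediate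
6 | 4,4,5,5-tetramethyl-2-(2-methylprop-1-en-1-yl)-1,3,2-dioxaborolane | CC(C)=CB1OC(C)(C)C(C)(C)O1 | starting material
7 | tert-butyl{[(3R)-3-ethenyl-3,5-dimethylhex-4-en-1-yl]oxy}dimethylsilane | C=C[C@@](C=C(C)C)(C)CCO[Si](C)(C)C(C)(C)C | intermediate
8 | (3R)-3-ethenyl-3,5-dimethylhex-4-en-1-ol | C=C[C@@](C=C(C)C)(C)CCO | intermediate
9 | (3R)-3-ethenyl-3,5-dimethylhex-4-enal | C=C[C@@](C=C(C)C)(C)CC=O | intermediate
10 | 4-tert-butoxy-4-oxobutanoic acid | OC(=O)CCC(=O)OC(C)(C)C | starting material
11 | (4R)-4-benzyl-1,3-oxazolidin-2-one | O=C1N[C@H](Cc2ccccc2)CO1 | starting material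
12 | 4-tert-butoxy-4-oxobutanoic pivalic anhydride | CC(C)(C)C(=O)OC(=O)CCC(=O)OC(C)(C)C | intermediate (not isolated)
13 | tert-butyl 4-[(4R)-4-benzyl-2-oxo-1,3-oxazolidin-3-yl]-4-oxobutanoate | CC(C)(C)OC(=O)CCC(=O)N1[C@H](Cc2ccccc2)COC1=O | intermediate
14 | di-n-butylboron (Z)-enolate of 13 | CCCCB(CCCC)O/C(=C\CC(=O)OC(C)(C)C)N1[C@H](Cc2ccccc2)COC1=O | intermediate (not isolated)
15 | tert-butyl (3R,4S,6R)-3-{[(4R)-4-benzyl-2-oxo-1,3-oxazolidin-3-yl]carbonyl}-6-ethenyl-4-hydroxy-6,8-dimethylnon-7-enoate | C=C[C@@](C=C(C)C)(C)C[C@H](O)[C@H](C(=O)N1[C@H](Cc2ccccc2)COC1=O)CC(=O)OC(C)(C)C | intermediate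
16 | tert-butyl (3R,4S,6R)-3-{[(4R)-4-benzyl-2-oxo-1,3-oxazolidin-3-yl]carbonyl}-4-[(tert-butyldimethylsilyl)oxy]-6-ethenyl-6,8-dimethylnon-7-enoate | C=C[C@@](C=C(C)C)(C)C[C@H](O[Si](C)(C)C(C)(C)C)[C@H](C(=O)N1[C@H](Cc2ccccc2)COC1=O)CC(=O)OC(C)(C)C | intermediate
17 | tert-butyl (3S,4S,6R)-4-[(tert-butyldimethylsilyl)oxy]-6-ethenyl-3-(hydroxymethyl)-6,8-dimethylnon-7-enoate | C=C[C@@](C=C(C)C)(C)C[C@H](O[Si](C)(C)C(C)(C)C)[C@H](CO)CC(=O)OC(C)(C)C | intermediate
18 | tert-butyl (3R,4S,6R)-4-[(tert-butyldimethylsilyl)oxy]-6-ethenyl-3-formyl-6,8-dimethylnon-7-enoate | C=C[C@@](C=C(C)C)(C)C[C@H](O[Si](C)(C)C(C)(C)C)[C@H](C=O)CC(=O)OC(C)(C)C | intermediate (key-step precursor)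
19 | chloro(methyl)aluminium alkoxide of 20 (aluminium on O6) | C=C[C@@]1(C)C[C@H](O[Si](C)(C)C(C)(C)C)[C@@H](CC(=O)OC(C)(C)C)[C@H](O[Al](C)Cl)[C@H]1C(C)=C | intermediate (not isolated)
20 | tert-butyl 2-[(1S,2R,3S,4R,6S)-6-[(tert-butyldimethylsilyl)oxy]-4-ethenyl-2-hydroxy-4-methyl-3-(prop-1-en-2-yl)cyclohexyl]acetate | C=C[C@@]1(C)C[C@H](O[Si](C)(C)C(C)(C)C)[C@@H](CC(=O)OC(C)(C)C)[C@H](O)[C@H]1C(C)=C | intermediate (key-step product)
21 | (3aS,4S,6R,7S,7aR)-4-[(tert-butyldimethylsilyl)oxy]-6-ethenyl-6-methyl-7-(prop-1-en-2-yl)hexahydro-1-benzofuran-2(3H)-one | C=C[C@@]1(C)C[C@H](O[Si](C)(C)C(C)(C)C)[C@H]2CC(=O)O[C@@H]2[C@H]1C(C)=C | intermediate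
22 | lithium enolate of 21 (C11=C12–OLi) | C=C[C@@]1(C)C[C@H](O[Si](C)(C)C(C)(C)C)[C@H]2C=C(O[Li])O[C@@H]2[C@H]1C(C)=C | intermediate (not isolated)
23 | (3aS,4S,6R,7S,7aR)-4-[(tert-butyldimethylsilyl)oxy]-3-[(dimethylamino)methyl]-6-ethenyl-6-methyl-7-(prop-1-en-2-yl)hexahydro-1-benzofuran-2(3H)-one (C11 epimers) | C=C[C@@]1(C)C[C@H](O[Si](C)(C)C(C)(C)C)[C@H]2C(CN(C)C)C(=O)O[C@@H]2[C@H]1C(C)=C | intermediate
24 | N-methyl quaternary ammonium iodide of 23 | C=C[C@@]1(C)C[C@H](O[Si](C)(C)C(C)(C)C)[C@H]2C(C[N+](C)(C)C)C(=O)O[C@@H]2[C@H]1C(C)=C.[I-] | intermediate (not isolated)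
25 | (3aS,4S,6R,7S,7aR)-4-[(tert-butyldimethylsilyl)oxy]-6-ethenyl-6-methyl-3-methylidene-7-(prop-1-en-2-yl)hexahydro-1-benzofuran-2(3H)-one | C=C[C@@]1(C)C[C@H](O[Si](C)(C)C(C)(C)C)[C@H]2C(=C)C(=O)O[C@@H]2[C@H]1C(C)=C | intermediate
26 | (3aR,4S,6R,7S,7aR)-6-ethenyl-4-hydroxy-6-methyl-3-methylidene-7-(prop-1-en-2-yl)hexahydro-1-benzofuran-2(3H)-one | C=C[C@@]1(C)C[C@H](O)[C@H]2C(=C)C(=O)O[C@@H]2[C@H]1C(C)=C | intermediate
27 | methyl (2R)-3-hydroxy-2-methylpropanoate | COC(=O)[C@H](C)CO | starting material
28 | methyl (2R)-3-[(tert-butyldimethylsilyl)oxy]-2-methylpropanoate | COC(=O)[C@H](C)CO[Si](C)(C)C(C)(C)C | intermediate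
29 | (2R)-3-[(tert-butyldimethylsilyl)oxy]-2-methylpropanoic acid | OC(=O)[C@H](C)CO[Si](C)(C)C(C)(C)C | intermediate
30 | (2R)-3-[(tert-butyldimethylsilyl)oxy]-2-methylpropanoic 2,4,6-trichlorobenzoic anhydride | Clc1cc(Cl)c(C(=O)OC(=O)[C@H](C)CO[Si](C)(C)C(C)(C)C)c(Cl)c1 | intermediate (not isolated)
31 | (3aR,4S,6R,7S,7aR)-6-ethenyl-6-methyl-3-methylidene-2-oxo-7-(prop-1-en-2-yl)octahydro-1-benzofuran-4-yl (2R)-3-[(tert-butyldimethylsilyl)oxy]-2-methylpropanoate | C=C[C@@]1(C)C[C@H](OC(=O)[C@H](C)CO[Si](C)(C)C(C)(C)C)[C@H]2C(=C)C(=O)O[C@@H]2[C@H]1C(C)=C | intermediate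
32 | (3aR,4S,6R,7R,7aR)-6-ethenyl-7-(3-hydroxyprop-1-en-2-yl)-6-methyl-3-methylidene-2-oxooctahydro-1-benzofuran-4-yl (2R)-3-[(tert-butyldimethylsilyl)oxy]-2-methylpropanoate | C=C[C@@]1(C)C[C@H](OC(=O)[C@H](C)CO[Si](C)(C)C(C)(C)C)[C@H]2C(=C)C(=O)O[C@@H]2[C@H]1C(=C)CO | intermediate
33 | (3aR,4S,6R,7R,7aR)-6-ethenyl-7-(3-hydroxyprop-1-en-2-yl)-6-methyl-3-methylidene-2-oxooctahydro-1-benzofuran-4-yl (2R)-3-hydroxy-2-methylpropanoate | C=C[C@@]1(C)C[C@H](OC(=O)[C@H](C)CO)[C@H]2C(=C)C(=O)O[C@@H]2[C@H]1C(=C)CO | target

## Step count and risk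

Total: 21 steps. Longest linear sequence: 18 steps (steps 1–6, 8–16 and 19–21). Imide 13 (step 7) and acid 29 (steps 17–18) are made in side branches.

**Step 12 (key step).** The most likely failure is diversion of the aluminium-bound aldehyde before the hindered alkene, which sits on a quaternary carbon, engages it. The Lewis acid can be held by the ester and silyl ether oxygens, C7 can epimerise or the silyloxy group can be lost by β-elimination, and a stepwise cationic course can end in chloride capture at C4. The fallback sets out from 16 and returns at 20; it reverses the polarity of the closure so that a preformed allyl-metal attacks the aldehyde. SeO2/t-BuOOH oxidation of the (E)-methyl of the prenyl-type alkene of 16 would give allylic alcohol F1. MsCl, LiCl and 2,4,6-collidine convert it into allylic chloride F2. LiBH4 and then Dess–Martin oxidation, as in steps 10 and 11, give chloro alcohol F3 and chloro aldehyde F4. CrCl2 in THF then forms the allylchromium species, which adds through its γ-carbon C5 to the C6 aldehyde (intramolecular Nozaki–Hiyama–Kishi-type allylation through a chair) to give 20.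

**Step 4.** The risks are incomplete face selectivity, competing α-substitution and slow boron-to-copper transfer of the β,β-disubstituted alkenyl group. The fallback sets out from 6 and returns at 15; it gives up catalytic control at C10 and relies on the auxiliary for separation. Suzuki–Miyaura coupling of 6 with (Z)-3-iodobut-2-en-1-ol (Pd(PPh3)4, aq. K3PO4, THF) would give dienol F5. Johnson–Claisen rearrangement (MeC(OEt)3, cat. EtCO2H, 140 °C) forms the C9–C10 bond and gives racemic ester F6, and i-Bu2AlH at −78 °C gives racemic aldehyde F7. The aldol of step 8 then gives 15 together with its C10 epimer F8, which is removed by chromatography. The price is half of the material.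

**Step 20.** The risks are over-oxidation of the allylic alcohol to the enal and competing attack at the C5 methine, on a substrate where an enal cannot be reduced back without endangering the enoate. The fallback sets out from 21 and returns at 33; it moves the oxidation ahead of the methylenation. SeO2/t-BuOOH on 21, with NaBH4/CeCl3·7H2O to return any enal, would give hydroxy lactone F9, and t-BuPh2SiCl/imidazole gives silyl ether F10. The sequence of steps 14 and 15 gives amine F11, ammonium salt F12 and methylene lactone F13. Brief HF·pyridine removes the secondary silyl group selectively to give alcohol F14, the esterification of step 19 with 29 gives ester F15, and prolonged HF·pyridine gives 33. This costs two extra steps.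

**Step 13.** The risk is loss of the C8 silyl group or protonation of the 1,1-disubstituted alkene before the hindered ester exchanges. The fallback sets out from 20 and returns at 21; it replaces acid catalysis by carboxyl activation. Me3SiOTf and 2,6-lutidine convert the tert-butyl ester into the silyl ester and cap O6, giving bis-silyl compound F16. K2CO3 in MeOH followed by a pH 4 work-up gives hydroxy acid F17, which EDC·HCl and DMAP close to 21.

## Further compounds

F1 | step 12 | tert-butyl (3R,4S,6R,7E)-3-{[(4R)-4-benzyl-2-oxo-1,3-oxazolidin-3-yl]carbonyl}-4-[(tert-butyldimethylsilyl)oxy]-6-ethenyl-9-hydroxy-6,8-dimethylnon-7-enoate | C=C[C@@](/C=C(\C)CO)(C)C[C@H](O[Si](C)(C)C(C)(C)C)[C@H](C(=O)N1[C@H](Cc2ccccc2)COC1=O)CC(=O)OC(C)(C)C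
F2 | step 12 | tert-butyl (3R,4S,6R,7E)-3-{[(4R)-4-benzyl-2-oxo-1,3-oxazolidin-3-yl]carbonyl}-4-[(tert-butyldimethylsilyl)oxy]-9-chloro-6-ethenyl-6,8-dimethylnon-7-enoate | C=C[C@@](/C=C(\C)CCl)(C)C[C@H](O[Si](C)(C)C(C)(C)C)[C@H](C(=O)N1[C@H](Cc2ccccc2)COC1=O)CC(=O)OC(C)(C)C
F3 | step 12 | tert-butyl (3S,4S,6R,7E)-4-[(tert-butyldimethylsilyl)oxy]-9-chloro-6-ethenyl-3-(hydroxymethyl)-6,8-dimethylnon-7-enoate | C=C[C@@](/C=C(\C)CCl)(C)C[C@H](O[Si](C)(C)C(C)(C)C)[C@H](CO)CC(=O)OC(C)(C)C
F4 | step 12 | tert-butyl (3R,4S,6R,7E)-4-[(tert-butyldimethylsilyl)oxy]-9-chloro-6-ethenyl-3-formyl-6,8-dimethylnon-7-enoate | C=C[C@@](/C=C(\C)CCl)(C)C[C@H](O[Si](C)(C)C(C)(C)C)[C@H](C=O)CC(=O)OC(C)(C)C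
F5 | step 4 | (2Z)-3,5-dimethylhexa-2,4-dien-1-ol | OC/C=C(/C)C=C(C)C
F6 | step 4 | ethyl 3-ethenyl-3,5-dimethylhex-4-enoate (racemic) | CCOC(=O)CC(C)(C=C)C=C(C)C
F7 | step 4 | 3-ethenyl-3,5-dimethylhex-4-enal (racemic) | O=CCC(C)(C=C)C=C(C)C
F8 | step 4 | tert-butyl (3R,4S,6S)-3-{[(4R)-4-benzyl-2-oxo-1,3-oxazolidin-3-yl]carbonyl}-6-ethenyl-4-hydroxy-6,8-dimethylnon-7-enoate (C10 epimer of 15) | C=C[C@](C=C(C)C)(C)C[C@H](O)[C@H](C(=O)N1[C@H](Cc2ccccc2)COC1=O)CC(=O)OC(C)(C)C
F9 | step 20 | (3aS,4S,6R,7R,7aR)-4-[(tert-butyldimethylsilyl)oxy]-6-ethenyl-7-(3-hydroxyprop-1-en-2-yl)-6-methylhexahydro-1-benzofuran-2(3H)-one | C=C[C@@]1(C)C[C@H](O[Si](C)(C)C(C)(C)C)[C@H]2CC(=O)O[C@@H]2[C@H]1C(=C)CO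
F10 | step 20 | tert-butyldiphenylsilyl ether of F9 at O15 | C=C[C@@]1(C)C[C@H](O[Si](C)(C)C(C)(C)C)[C@H]2CC(=O)O[C@@H]2[C@H]1C(=C)CO[Si](c3ccccc3)(c4ccccc4)C(C)(C)C
F11 | step 20 | 11-[(dimethylamino)methyl] derivative of F10 (C11 epimers) | C=C[C@@]1(C)C[C@H](O[Si](C)(C)C(C)(C)C)[C@H]2C(CN(C)C)C(=O)O[C@@H]2[C@H]1C(=C)CO[Si](c3ccccc3)(c4ccccc4)C(C)(C)C
F12 | step 20 | N-methyl quaternary ammonium iodide of F11 | C=C[C@@]1(C)C[C@H](O[Si](C)(C)C(C)(C)C)[C@H]2C(C[N+](C)(C)C)C(=O)O[C@@H]2[C@H]1C(=C)CO[Si](c3ccccc3)(c4ccccc4)C(C)(C)C.[I-]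
F13 | step 20 | 15-(tert-butyldiphenylsilyloxy) analogue of methylene lactone 25 | C=C[C@@]1(C)C[C@H](O[Si](C)(C)C(C)(C)C)[C@H]2C(=C)C(=O)O[C@@H]2[C@H]1C(=C)CO[Si](c3ccccc3)(c4ccccc4)C(C)(C)C
F14 | step 20 | 15-(tert-butyldiphenylsilyloxy) analogue of alcohol 26 | C=C[C@@]1(C)C[C@H](O)[C@H]2C(=C)C(=O)O[C@@H]2[C@H]1C(=C)CO[Si](c3ccccc3)(c4ccccc4)C(C)(C)C
F15 | step 20 | 15-O-tert-butyldiphenylsilyl ether of 32 | C=C[C@@]1(C)C[C@H](OC(=O)[C@H](C)CO[Si](C)(C)C(C)(C)C)[C@H]2C(=C)C(=O)O[C@@H]2[C@H]1C(=C)CO[Si](c3ccccc3)(c4ccccc4)C(C)(C)C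
F16 | step 13 | trimethylsilyl ester and O6 trimethylsilyl ether of F17 | C=C[C@@]1(C)C[C@H](O[Si](C)(C)C(C)(C)C)[C@@H](CC(=O)O[Si](C)(C)C)[C@H](O[Si](C)(C)C)[C@H]1C(C)=C
F17 | step 13 | 2-[(1S,2R,3S,4R,6S)-6-[(tert-butyldimethylsilyl)oxy]-4-ethenyl-2-hydroxy-4-methyl-3-(prop-1-en-2-yl)cyclohexyl]acetic acid | C=C[C@@]1(C)C[C@H](O[Si](C)(C)C(C)(C)C)[C@@H](CC(=O)O)[C@H](O)[C@H]1C(C)=C
A1 | alternative 1 | methyl (2E)-2-(acetoxymethyl)-4-[(tert-butyldimethylsilyl)oxy]-8-{[(tert-butyldimethylsilyl)oxy]methyl}-6-ethenyl-7-formyl-6-methylnona-2,8-dienoate, configured at C5, C8 and C10 as in 33 | O=C[C@@H](C(=C)CO[Si](C)(C)C(C)(C)C)[C@@](C)(C=C)C[C@H](O[Si](C)(C)C(C)(C)C)/C=C(\COC(C)=O)C(=O)OC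
A2 | alternative 1 | 8,15-bis(tert-butyldimethylsilyl) ether of the 8,15-diol α-methylene lactone | C=C[C@@]1(C)C[C@H](O[Si](C)(C)C(C)(C)C)[C@H]2C(=C)C(=O)O[C@@H]2[C@H]1C(=C)CO[Si](C)(C)C(C)(C)C
A3 | alternative 2 | cis-fused bicyclo[4.2.0]oct-7-en-2-one with the C1=C4 cyclobutene: 6-methyl at C10, 8-(silyloxymethyl) at C4, 4-silyloxy at C8, 3-(2-methoxy-2-oxoethyl) at C7 | C[C@]12C[C@H](O[Si](C)(C)C(C)(C)C)[C@@H](CC(=O)OC)C(=O)[C@H]1C(CO[Si](C)(C)C(C)(C)C)=C2
A4 | alternative 2 | methyl 2-[5-(tert-butyldimethylsilyloxy)-3-ethenyl-3-methyl-6-oxo... cyclohexyl]acetate, i.e. the C6 ketone with the C10 vinyl and the C5 3-(silyloxy)prop-1-en-2-yl group cis | C=C[C@@]1(C)C[C@H](O[Si](C)(C)C(C)(C)C)[C@@H](CC(=O)OC)C(=O)[C@H]1C(=C)CO[Si](C)(C)C(C)(C)C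
A5 | alternative 3 | ten-membered allylic lactone (C1 carbonyl, O–C3H2, C4=C5 alkene bearing the CH2O-4-methoxybenzyl group) fused to the 6,12-γ-lactone, 8-silyloxy; C10 and the alkene geometry left open | CC1C[C@H](O[Si](C)(C)C(C)(C)C)[C@H]2CC(=O)O[C@@H]2C=C(COCc3ccc(OC)cc3)COC1=O
A6 | alternative 3 | cyclohexanecarboxylic acid with C1 carboxyl on quaternary C10, the 6,12-γ-lactone, 8-silyloxy and the C5 3-(4-methoxybenzyloxy)prop-1-en-2-yl group | OC(=O)[C@@]1(C)C[C@H](O[Si](C)(C)C(C)(C)C)[C@H]2CC(=O)O[C@@H]2[C@H]1C(=C)COCc3ccc(OC)cc3
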